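**Retrosynthetic overview**
1. Target 17 ⇒ (global hydrogenolysis) nonabenzyl ether 16 ⇒ (Rubottom oxidation, C3–OH trans to the C2 aryl) flavanone 13.
2. Key disconnection: the lower ring C of 13 is opened at O1–C8a and at C3–C4. This gives the ortho-fluoro benzoate 8 (ester carbon = C4, C–F carbon = C8a) and the C,O-dilithio derivative 11 of (R)-bromohydrin 10 (O1–C2–C3, C2 stereocentre in place).
3. Enabling feature: in the lower chroman-4-one, the ring-A carbon C8a that carries O1 is ortho to C4a, which carries the C4 carbonyl, and O1 and C3 are 1,3-related through C2. An ester on C4a next to C8a–F is therefore a 1,3-dielectrophile, and the ketone formed at C4 by C-acylation activates C8a for displacement of fluoride by the O1 alkoxide.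
4. 8 ⇒ directed ortho-lithiation/methoxycarbonylation of 6 ⇒ Friedel–Crafts 4β-arylation (upper C4–lower C8 bond, upper C4 stereocentre) of the C4-oxidised penta-O-benzyl-(−)-epicatechin 3 with 1,3-bis(benzyloxy)-5-fluorobenzene 5.
5. Ring order: upper rings A, C and B come intact from (−)-epicatechin; lower ring A is attached in step 4; lower ring B arrives with 10; lower ring C is closed last, in the key step.

Key step: step 7

Assumption (chemistry): (−)-epicatechin, 5-fluororesorcinol and 2-bromo-1-[3,4-bis(benzyloxy)phenyl]ethan-1-one are taken as purchased; the C4 configuration of ether 3 is drawn as 4β but is of no consequence, because C4 is re-ionised in step 4.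

**Step 1**
Reactants: 1 (−)-epicatechin
Product: 2 penta-O-benzyl-(−)-epicatechin
Conditions: NaH, BnBr, DMF, −20 °C to rt
Reagents that add atoms: benzyl bromide, BrCc1ccccc1
Why: Williamson ether synthesis: NaH generates the four phenoxides and the C3 alkoxide, which are benzylated by SN2 on benzyl bromide, and the low temperature avoids base-induced opening of ring C so that C2 and C3 keep their configuration.

**Step 2**
Reactants: 2 penta-O-benzyl-(−)-epicatechin
Product: 3 4β-(2-ethoxyethoxy)-penta-O-benzyl-(−)-epicatechin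
Conditions: DDQ, 2-ethoxyethanol, CH2Cl2, rt
Reagents that add atoms: 2-ethoxyethanol, CCOCCO
Why: DDQ benzylic oxidation: hydride abstraction from C4 gives the flavan-4-yl cation stabilised by the three oxygen donors of ring A, which the alcohol captures anti to the cis C2 aryl and C3 benzyloxy groups to give the 4β ether.

**Step 3**
Reactants: 4 5-fluororesorcinol
Product: 5 1,3-bis(benzyloxy)-5-fluorobenzene
Conditions: BnBr, K2CO3, DMF, 60 °C
Reagents that add atoms: benzyl bromide, BrCc1ccccc1
Why: Williamson ether synthesis on both phenols with K2CO3 as base; no stereocentre is involved.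

**Step 4**
Reactants: 3 4β-(2-ethoxyethoxy)-penta-O-benzyl-(−)-epicatechin, 5 1,3-bis(benzyloxy)-5-fluorobenzene
Product: 6 4β-[2,4-bis(benzyloxy)-6-fluorophenyl]-penta-O-benzyl-(−)-epicatechin
Conditions: 5 (large excess), TMSOTf (cat.), CH2Cl2, −78 to −40 °C, slow addition of 3
Reagents that add atoms: none
Why: Friedel–Crafts alkylation by the SN1 route: TMSOTf ionises the C4 ether, and the arene, kept in large excess so that it should outcompete ring A of the flavan, attacks through its least hindered activated carbon (para to one benzyloxy group, next to fluorine) on the face opposite the cis C2 aryl and C3 benzyloxy groups, which sets C4 as R (3,4-trans, 4β).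

**Step 5**
Reactants: 6 4β-[2,4-bis(benzyloxy)-6-fluorophenyl]-penta-O-benzyl-(−)-epicatechin
Product: 8 methyl 4,6-bis(benzyloxy)-2-fluoro-3-(penta-O-benzyl-epicatechin-4β-yl)benzoate, via aryllithium 7 (not isolated)
Conditions: lithium 2,2,6,6-tetramethylpiperidide (from the amine and n-BuLi), THF, −78 °C; then ClCO2Me, −78 °C
Reagents that add atoms: methyl chloroformate, COC(Cl)=O
Why: Directed ortho-metalation followed by acyl substitution: the only C–H flanked by fluorine and a benzyloxy group is the most acidic aryl C–H of 6, the hindered amide base does not attack benzyl ethers, and the aryllithium is acylated at −78 °C before it can lose LiF.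

**Step 6**
Reactants: 9 2-bromo-1-[3,4-bis(benzyloxy)phenyl]ethan-1-one
Product: 10 (1R)-2-bromo-1-[3,4-bis(benzyloxy)phenyl]ethan-1-ol
Conditions: (R)-2-methyl-CBS-oxazaborolidine (cat.), BH3·SMe2, THF, 0 °C
Reagents that add atoms: none
Why: Corey–Bakshi–Shibata reduction: the (R)-oxazaborolidine–borane complex delivers hydride to one face of the aryl ketone, with the aryl group as the large substituent, and so sets the carbinol centre as R.

**Step 7**
Reactants: 10 (1R)-2-bromo-1-[3,4-bis(benzyloxy)phenyl]ethan-1-ol, 8 methyl 4,6-bis(benzyloxy)-2-fluoro-3-(penta-O-benzyl-epicatechin-4β-yl)benzoate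
Product: 13 (2S)-5,7-bis(benzyloxy)-2-[3,4-bis(benzyloxy)phenyl]-8-(penta-O-benzyl-epicatechin-4β-yl)chroman-4-one, via dilithio alkoxide 11 (not isolated), via lithium aldolate 12 (not isolated)
Conditions: 10, n-BuLi, Et2O, −78 °C; t-BuLi (2 equiv), −78 °C; then 8 in THF, −78 to 0 °C; aq NH4Cl
Reagents that add atoms: none
Why: Proposed new method: deprotonation of the hydroxyl and bromine–lithium exchange convert 10 into the β-oxido alkyllithium 11, whose carbanion (future C3) adds to the ester carbon of 8 (future C4) far faster than the lithium alkoxide does, and collapse of the tetrahedral adduct on warming releases the ortho-fluoro aryl ketone as its lithium aldolate 12. The new C4 carbonyl then activates the adjacent C8a–F carbon, and the benzylic alkoxide O1, held two atoms from C3, closes the lower ring C by intramolecular nucleophilic aromatic substitution (addition–elimination through a six-membered transition state and a ketone-stabilised σ-adduct), expelling LiF. The closest known reaction type is the tandem C-acylation/intramolecular SNAr annulation of ketone enolates with 2-fluorobenzoyl electrophiles that gives chromones and flavones, combined with the known reactivity of β-oxido alkyllithiums toward carbonyl electrophiles at −78 °C; the new element is an sp3 C,O-dianion, so that a chroman-4-one with an intact C2 stereocentre should result. No stereocentre is created: C2 comes from 10 with its C–O bond untouched, and its descriptor changes from R to S only because C3 loses priority. The step needs mono-addition (secured by the di-ortho-substituted, twisted aryl ketone and near-stoichiometric 11), ring closure faster than retro-aldol cleavage of 12 (secured by fluoride ortho to the carbonyl and a temperature not above 0 °C) and the absence of a competing internal nucleophile (secured by the benzyl ether on the upper O3, which as an alkoxide would close a five-membered ring onto C8a).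

**Step 8**
Reactants: 13 (2S)-5,7-bis(benzyloxy)-2-[3,4-bis(benzyloxy)phenyl]-8-(penta-O-benzyl-epicatechin-4β-yl)chroman-4-one
Product: 16 (2R,3R)-5,7-bis(benzyloxy)-2-[3,4-bis(benzyloxy)phenyl]-3-hydroxy-8-(penta-O-benzyl-epicatechin-4β-yl)chroman-4-one, via trimethylsilyl enol ether 14 (not isolated), via silyloxy epoxide 15 (not isolated)
Conditions: TMSOTf, Et3N, CH2Cl2, 0 °C; then dimethyldioxirane, acetone/CH2Cl2, −40 °C; then citric acid, MeOH, rt
Reagents that add atoms: dimethyldioxirane, CC1(C)OO1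
Why: Rubottom oxidation: soft enolisation toward C3, the only enolisable position, gives the silyl enol ether, dimethyldioxirane epoxidises it on the face opposite the C2 aryl group, and methanolysis of the silyloxy epoxide gives the α-hydroxy ketone with C3 set as R (2,3-trans).

**Step 9**
Reactants: 16 (2R,3R)-5,7-bis(benzyloxy)-2-[3,4-bis(benzyloxy)phenyl]-3-hydroxy-8-(penta-O-benzyl-epicatechin-4β-yl)chroman-4-one
Product: 17 epicatechin-(4β→8)-(2R,3R)-taxifolin (target)
Conditions: H2 (1 atm), Pd(OH)2/C, THF/MeOH, rt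
Reagents that add atoms: none
Why: Hydrogenolysis of all nine benzyl ethers over Pd(OH)2 on carbon under neutral conditions should leave the aryl ketone, the C4–C8 bond and all five stereocentres untouched.

**Compound list**
1 | (−)-epicatechin, (2R,3R)-2-(3,4-dihydroxyphenyl)chromane-3,5,7-triol | C1c2c(O)cc(O)cc2O[C@H](c2ccc(O)c(O)c2)[C@@H]1O | starting material
2 | (2R,3R)-3,5,7-tris(benzyloxy)-2-[3,4-bis(benzyloxy)phenyl]chromane (penta-O-benzyl-(−)-epicatechin) | C1c2c(OCc5ccccc5)cc(OCc5ccccc5)cc2O[C@H](c2ccc(OCc5ccccc5)c(OCc5ccccc5)c2)[C@@H]1OCc5ccccc5 | intermediate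
3 | (2R,3R,4S)-3,5,7-tris(benzyloxy)-2-[3,4-bis(benzyloxy)phenyl]-4-(2-ethoxyethoxy)chromane (4β ether, trans to the 3-benzyloxy group) | CCOCCO[C@H]1c2c(OCc5ccccc5)cc(OCc5ccccc5)cc2O[C@H](c2ccc(OCc5ccccc5)c(OCc5ccccc5)c2)[C@@H]1OCc5ccccc5 | intermediate
4 | 5-fluorobenzene-1,3-diol (5-fluororesorcinol) | Oc1cc(O)cc(F)c1 | starting material
5 | 1,3-bis(benzyloxy)-5-fluorobenzene | Fc1cc(OCc2ccccc2)cc(OCc2ccccc2)c1 | intermediate
6 | (2R,3R,4R)-3,5,7-tris(benzyloxy)-2-[3,4-bis(benzyloxy)phenyl]-4-[2,4-bis(benzyloxy)-6-fluorophenyl]chromane (2,3-cis-3,4-trans, 4β-aryl) | c1c(OCc5ccccc5)cc(OCc5ccccc5)c([C@H]3c4c(OCc5ccccc5)cc(OCc5ccccc5)cc4O[C@H](c4ccc(OCc5ccccc5)c(OCc5ccccc5)c4)[C@@H]3OCc5ccccc5)c1F | intermediate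
7 | aryllithium from 6, lithiated at the ring carbon between fluorine and benzyloxy: {4,6-bis(benzyloxy)-2-fluoro-3-[(2R,3R,4R)-3,5,7-tris(benzyloxy)-2-[3,4-bis(benzyloxy)phenyl]chroman-4-yl]phenyl}lithium | [Li]c1c(OCc5ccccc5)cc(OCc5ccccc5)c([C@H]3c4c(OCc5ccccc5)cc(OCc5ccccc5)cc4O[C@H](c4ccc(OCc5ccccc5)c(OCc5ccccc5)c4)[C@@H]3OCc5ccccc5)c1F | intermediate (not isolated)
8 | methyl 4,6-bis(benzyloxy)-2-fluoro-3-{(2R,3R,4R)-3,5,7-tris(benzyloxy)-2-[3,4-bis(benzyloxy)phenyl]chroman-4-yl}benzoate | COC(=O)c1c(OCc5ccccc5)cc(OCc5ccccc5)c([C@H]3c4c(OCc5ccccc5)cc(OCc5ccccc5)cc4O[C@H](c4ccc(OCc5ccccc5)c(OCc5ccccc5)c4)[C@@H]3OCc5ccccc5)c1F | intermediate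
9 | 2-bromo-1-[3,4-bis(benzyloxy)phenyl]ethan-1-one | O=C(CBr)c1ccc(OCc2ccccc2)c(OCc2ccccc2)c1 | starting material
10 | (1R)-2-bromo-1-[3,4-bis(benzyloxy)phenyl]ethan-1-ol | O[C@H](c1ccc(OCc2ccccc2)c(OCc2ccccc2)c1)CBr | intermediate
11 | lithium (1S)-1-[3,4-bis(benzyloxy)phenyl]-2-lithioethan-1-olate (same spatial arrangement as 10) | [Li]O[C@H](c1ccc(OCc2ccccc2)c(OCc2ccccc2)c1)C[Li] | intermediate (not isolated)
12 | lithium (1S)-1-[3,4-bis(benzyloxy)phenyl]-3-oxo-3-{4,6-bis(benzyloxy)-2-fluoro-3-[(2R,3R,4R)-3,5,7-tris(benzyloxy)-2-[3,4-bis(benzyloxy)phenyl]chroman-4-yl]phenyl}propan-1-olate | [Li]O[C@H](c1ccc(OCc2ccccc2)c(OCc2ccccc2)c1)CC(=O)c1c(OCc5ccccc5)cc(OCc5ccccc5)c([C@H]3c4c(OCc5ccccc5)cc(OCc5ccccc5)cc4O[C@H](c4ccc(OCc5ccccc5)c(OCc5ccccc5)c4)[C@@H]3OCc5ccccc5)c1F | intermediate (not isolated)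
13 | (2S)-5,7-bis(benzyloxy)-2-[3,4-bis(benzyloxy)phenyl]-8-{(2R,3R,4R)-3,5,7-tris(benzyloxy)-2-[3,4-bis(benzyloxy)phenyl]chroman-4-yl}chroman-4-one | O=C1c2c(OCc5ccccc5)cc(OCc5ccccc5)c([C@H]3c4c(OCc5ccccc5)cc(OCc5ccccc5)cc4O[C@H](c4ccc(OCc5ccccc5)c(OCc5ccccc5)c4)[C@@H]3OCc5ccccc5)c2O[C@H](c2ccc(OCc5ccccc5)c(OCc5ccccc5)c2)C1 | intermediate
14 | (2S)-5,7-bis(benzyloxy)-2-[3,4-bis(benzyloxy)phenyl]-8-{(2R,3R,4R)-3,5,7-tris(benzyloxy)-2-[3,4-bis(benzyloxy)phenyl]chroman-4-yl}-4-[(trimethylsilyl)oxy]-2H-chromene | C[Si](C)(C)OC=1c2c(OCc5ccccc5)cc(OCc5ccccc5)c([C@H]3c4c(OCc5ccccc5)cc(OCc5ccccc5)cc4O[C@H](c4ccc(OCc5ccccc5)c(OCc5ccccc5)c4)[C@@H]3OCc5ccccc5)c2O[C@H](c2ccc(OCc5ccccc5)c(OCc5ccccc5)c2)C=1 | intermediate (not isolated)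
15 | 3,4-epoxide of 14: 4-[(trimethylsilyl)oxy]-3,4-epoxychromane with the oxirane oxygen on the ring face opposite the C2 aryl group, other substituents as in 14 | C[Si](C)(C)O[C@]16c2c(OCc5ccccc5)cc(OCc5ccccc5)c([C@H]3c4c(OCc5ccccc5)cc(OCc5ccccc5)cc4O[C@H](c4ccc(OCc5ccccc5)c(OCc5ccccc5)c4)[C@@H]3OCc5ccccc5)c2O[C@H](c2ccc(OCc5ccccc5)c(OCc5ccccc5)c2)[C@H]1O6 | intermediate (not isolated)
16 | (2R,3R)-5,7-bis(benzyloxy)-2-[3,4-bis(benzyloxy)phenyl]-3-hydroxy-8-{(2R,3R,4R)-3,5,7-tris(benzyloxy)-2-[3,4-bis(benzyloxy)phenyl]chroman-4-yl}chroman-4-one (2,3-trans) | O=C1c2c(OCc5ccccc5)cc(OCc5ccccc5)c([C@H]3c4c(OCc5ccccc5)cc(OCc5ccccc5)cc4O[C@H](c4ccc(OCc5ccccc5)c(OCc5ccccc5)c4)[C@@H]3OCc5ccccc5)c2O[C@H](c2ccc(OCc5ccccc5)c(OCc5ccccc5)c2)[C@H]1O | intermediate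
17 | (2R,3R)-2-(3,4-dihydroxyphenyl)-8-[(2R,3R,4R)-2-(3,4-dihydroxyphenyl)-3,5,7-trihydroxychroman-4-yl]-3,5,7-trihydroxychroman-4-one, epicatechin-(4β→8)-taxifolin | O=C1c2c(O)cc(O)c([C@H]3c4c(O)cc(O)cc4O[C@H](c4ccc(O)c(O)c4)[C@@H]3O)c2O[C@H](c2ccc(O)c(O)c2)[C@H]1O | target

**Step count and risks**
Total step count: 9. Longest linear sequence: 7 steps (1, 2, 4, 5, 7, 8, 9 from (−)-epicatechin).

Steps most likely to fail:

Step 7 (proposed cascade). What may go wrong: a second organolithium may add to the ketone as it is released; the dilithio species may undergo β-elimination before it meets the ester; or the lithium aldolate may undergo retro-aldol cleavage before ring closure, which would erode the C2 configuration. Fallback with known chemistry, setting out from 6 and returning at 13: 6 is lithiated as in step 5 and quenched with N-methoxy-N-methylacetamide to give the methyl ketone 1-[4,6-bis(benzyloxy)-2-fluoro-3-(penta-O-benzyl-epicatechin-4β-yl)phenyl]ethan-1-one F1. Its boron enolate (the enantiomer of Ipc2BCl matched to the S carbinol, Et3N, −78 °C) undergoes an asymmetric aldol addition to 3,4-bis(benzyloxy)benzaldehyde to give the β-hydroxy ketone (3S)-3-[3,4-bis(benzyloxy)phenyl]-1-[4,6-bis(benzyloxy)-2-fluoro-3-(penta-O-benzyl-epicatechin-4β-yl)phenyl]-3-hydroxypropan-1-one F2. Its carbinol epimer is a diastereomer because of the upper unit and should be removable by chromatography. K2CO3 in DMF at room temperature then closes ring C by intramolecular nucleophilic aromatic substitution to give 13. This route forms C2–C3 by aldol addition and no longer depends on the organodilithium.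

Step 4. What may go wrong: the flavan-4-yl cation may be captured by ring A of unreacted 3 or of product 6 (self-condensation to oligomers) faster than by the less nucleophilic fluoroarene, and attack at the arene carbon between the two benzyloxy groups may compete. Fallback, setting out from 3 and returning at 6: 3 is coupled under the same Lewis-acid conditions with commercial 3,5-bis(benzyloxy)phenol, a phloroglucinol-type nucleophile that matches ring A in reactivity and should react ortho to its free hydroxyl, to give the phenol 3,5-bis(benzyloxy)-2-(penta-O-benzyl-epicatechin-4β-yl)phenol F3. Deoxyfluorination of the phenol (PhenoFluor, CsF, toluene, 110 °C) then gives 6.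

Step 5. What may go wrong: deprotonation at another site (a benzylic C–H or an aryl C–H of the upper ring A), or loss of LiF from the ortho-fluoro aryllithium to give an aryne. Fallback, setting out from 3 and returning at 8: the ester is brought in with the arene. Methyl 2,4,6-trihydroxybenzoate is dibenzylated (BnBr, K2CO3) to methyl 2,4-bis(benzyloxy)-6-hydroxybenzoate F4, which is coupled with 3 (TMSOTf, CH2Cl2) ortho to its free hydroxyl to give the salicylate methyl 4,6-bis(benzyloxy)-2-hydroxy-3-(penta-O-benzyl-epicatechin-4β-yl)benzoate F5. Deoxyfluorination of this ester-activated phenol through its aryl fluorosulfate (SO2F2, NMe4F, DMF) gives 8 without any organolithium step on the large intermediate.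

**Further compounds**
F1 | step 7 | 1-{4,6-bis(benzyloxy)-2-fluoro-3-[(2R,3R,4R)-3,5,7-tris(benzyloxy)-2-[3,4-bis(benzyloxy)phenyl]chroman-4-yl]phenyl}ethan-1-one | CC(=O)c1c(OCc5ccccc5)cc(OCc5ccccc5)c([C@H]3c4c(OCc5ccccc5)cc(OCc5ccccc5)cc4O[C@H](c4ccc(OCc5ccccc5)c(OCc5ccccc5)c4)[C@@H]3OCc5ccccc5)c1F
F2 | step 7 | (3S)-3-[3,4-bis(benzyloxy)phenyl]-1-{4,6-bis(benzyloxy)-2-fluoro-3-[(2R,3R,4R)-3,5,7-tris(benzyloxy)-2-[3,4-bis(benzyloxy)phenyl]chroman-4-yl]phenyl}-3-hydroxypropan-1-one | O[C@H](c1ccc(OCc2ccccc2)c(OCc2ccccc2)c1)CC(=O)c1c(OCc5ccccc5)cc(OCc5ccccc5)c([C@H]3c4c(OCc5ccccc5)cc(OCc5ccccc5)cc4O[C@H](c4ccc(OCc5ccccc5)c(OCc5ccccc5)c4)[C@@H]3OCc5ccccc5)c1F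
F3 | step 4 | 3,5-bis(benzyloxy)-2-(penta-O-benzyl-epicatechin-4β-yl)phenol (2,3-cis-3,4-trans flavan, same spatial arrangement as 6) | c1c(OCc5ccccc5)cc(OCc5ccccc5)c([C@H]3c4c(OCc5ccccc5)cc(OCc5ccccc5)cc4O[C@H](c4ccc(OCc5ccccc5)c(OCc5ccccc5)c4)[C@@H]3OCc5ccccc5)c1O
F4 | step 5 | methyl 2,4-bis(benzyloxy)-6-hydroxybenzoate | COC(=O)c1c(O)cc(OCc2ccccc2)cc1OCc1ccccc1
F5 | step 5 | methyl 4,6-bis(benzyloxy)-2-hydroxy-3-(penta-O-benzyl-epicatechin-4β-yl)benzoate (2,3-cis-3,4-trans flavan, same spatial arrangement as 8) | COC(=O)c1c(OCc5ccccc5)cc(OCc5ccccc5)c([C@H]3c4c(OCc5ccccc5)cc(OCc5ccccc5)cc4O[C@H](c4ccc(OCc5ccccc5)c(OCc5ccccc5)c4)[C@@H]3OCc5ccccc5)c1O
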